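The data were computed with constants of no real substance; the scatter is artificial.

Late in a run, what matters is which substrate still feeds the product faster. In the west run the left-handed substrate falls faster and so thins out sooner. At some moment the two rates must meet.

the same everywhere: gas 5.9 mM (held)
- west: left-handed substrate 0.10 M; right-handed substrate 0.10 M; catalyst 0.14 mol%; run made earlier
- south-east: left-handed substrate 0.10 M; right-handed substrate 0.10 M; catalyst 0.22 mol%; run made earlier
- north: left-handed substrate 0.15 M; right-handed substrate 0.15 M; catalyst 0.1 mol%; run made earlier
- flask: left-handed substrate 0.10 M; right-handed substrate 0.10 M; catalyst 0.1 mol%; time 15 min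

- west (time / min: left-handed product / %, right-handed product / %, left-handed substrate / %): 1.33: 5, 4, 41; 2.00: 5, 6, 40; 3.00: 10, 8, 39; 5.00: 19, 10, 33; 10.0: 28, 24, 19; 15.0: 29, 30, 11
- south-east (time / min: left-handed product / %, right-handed product / %, left-handed substrate / %): 2.50: 17, 6, 39; 5.00: 19, 19, 27; 8.00: 31, 24, 16; 10.0: 32, 31, 10; 12.0: 34, 37, 7; 15.0: 37, 38, 7
- north (time / min: left-handed product / %, right-handed product / %, left-handed substrate / %): 1.33: 6, 4, 46; 2.50: 11, 7, 38; 4.00: 14, 13, 34; 8.00: 24, 23, 23; 15.0: 31, 33, 10

(readings scatter by 2 percentage points)

- catalyst is single-handed; left-handed substrate and right-handed substrate are mirror images of each other, charged as a racemate, each of them at the stated concentration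
- at the start none of coupling partner is dissolved
- the numbers in the tables scatter by 2 percentage points (one standard deviation)
- on the list of suspects stand: coupling partner + catalyst + left-handed substrate -> catalyst + left-handed product; coupling partner + catalyst + right-handed substrate -> catalyst + right-handed product; left-handed product <-> right-handed product; gas <-> coupling partner
- an excess is the difference of the two amounts in percent of their sum
- an excess is below zero if the other one leads

- excess of left-handed product over right-handed product in the product at 20 s
- excess of left-handed product over right-handed product in the product at 15 min
- part of the left-handed substrate and right-handed substrate charged together that has reacted at 15 min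

Treat each substrate as pseudo-first-order, with rate constants kL (left-handed) and kR (right-handed) proportional to catalyst concentration. The last west reading leaves 11% of left-handed substrate. The mass balance leaves 30.0% of right-handed substrate. Each started at half of what was charged together. Scaled to the flask's catalyst, that gives kL = 0.0721 min⁻¹ and kR = 0.0243 min⁻¹.

The two rates are equal at t× = ln(kL/kR)/(kL − kR). For the flask that is 22.7 min, the crossing time: the moment at which both substrates react equally fast.

But that rests on one run. The north run, with its different substrate charge and catalyst loading, gives kL = 0.0715 min⁻¹, which agrees.

Its kR is 0.0291 min⁻¹, though, and right-handed substrate comes by difference from three scattered readings. So you should recompute. The crossing moves to 21.2 min, still later than the flask's 15 min.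

A second doubt: the products interconvert, so does the excess follow the rates? It lags them. Yet interconversion drains an excess towards zero, not past it. So my reckoning keeps the flask's excess positive at the end, since the crossing comes later than 15 min, with 48.3% reacted. I set no early excess of my own.

The forecast gives an excess of 30% at 20 s, an excess of 1% at 15 min, and 51% reacted at 15 min, reasoning that the products stay close, “so they racemise quickly”.

The flask gives an excess of 36.3% at 20 s, an excess of 1.57% at 15 min, and 50.0% reacted at 15 min.

    coupling partner + catalyst + left-handed substrate → catalyst + left-handed product (k = 1.20 × 10⁵ L² mol⁻² min⁻¹)
    coupling partner + catalyst + right-handed substrate → catalyst + right-handed product (k = 52000 L² mol⁻² min⁻¹)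
    left-handed product ⇌ right-handed product (k = 0.260 min⁻¹)
    gas ⇌ coupling partner, rate k4*(csat - [coupling partner]) (kL = 36.0 min⁻¹)

The forecast's early excess was lower than the flask's. At the flask's end, 36% of the left-handed and 64% of the right-handed charge remain, yet the left-handed rate is still the faster. Now take the neighbour with 0.4 mol% of catalyst. Scaling the crossing time by catalyst puts it at 5.69 min, earlier than 15 min. That neighbour ended with 45.9% of right-handed product and an excess of −1.82%.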